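Two questions stand on one flask, birch, and I begin from a count, because a rate constant says how fast a reaction goes but not where it stops.

| flask | electrophile | free base | protonated nucleophile | remark | time |
|---|---|---|---|---|---|
| birch | 0.074 M | 0.148 M | 0.0814 M | the very flask that is asked about, followed so far |  |
| ash | 0.11 M | 0.148 M | 0.0814 M | run made earlier |  |
| flask | 0.074 M | 0.148 M | 0.0814 M |  | 2.5 d |

| run | time / h | electrophile / % | target / % |
|---|---|---|---|
| birch | 4.00 | 27.1 | 71.9 |
| birch | 8.00 | 16.1 | 83.6 |
| birch | 10.0 | 13.1 | 88.0 |
| birch | 15.0 | 7.5 | 92.8 |
| birch | 20.0 | 4.7 | 95.1 |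
| ash | 5.00 | 39.1 | 61.0 |
| ash | 10.0 | 30.7 | 68.6 |
| ash | 15.0 | 27.8 | 72.0 |
| ash | 20.0 | 26.7 | 74.0 |
| ash | 25.0 | 26.5 | 74.3 |

(standard deviation of a reading: 0.5 percentage points)

1. part of the electrophile that has reacted at 2.5 d
2. share of free nucleophile in free nucleophile and protonated nucleophile together, at 2.5 d

- the earlier runs do not show how much of nucleophile is bound; that part of a forecast is a guess

I divide the protonated nucleophile charged by the electrophile charged. For birch this gives 1.10, and I carry this equivalent ratio, protonated nucleophile per electrophile charged. A ratio of one is the zero of my scale: the flask in which the two charges match. The ash run tests the ratio. Its electrophile reads 26.7% and then 26.5% of the charge, so within the scatter of a reading it has stopped falling, with its target reading 74.3%. The ratio in ash is 74.0%, which comes from the charges and not from the readings. So I take each electrophile to use one nucleophile, and a ratio below one to be the reacted fraction at which a flask stops, the nucleophile being the limiting reagent.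

Birch stands 0.100 above one, so its electrophile is the limiting reagent. Nearly all of its electrophile has reacted by 20.0 h, and the asked time is 3.00 times as long, so I commit to a conversion close to the whole charge. The readings do not show how much nucleophile is bound, so the free share is a guess for me too.

The forecast gives 99.5% reacted, within 98.6% to 99.9%, and 85% free, within 50% to 98%, holding that “the free share hardly changes”.

The flask gives 99.8% reacted and 94.6% free, so the free share stands 9.6 percentage points above the forecast's figure.

    electrophile + nucleophile → acid set free + target (k = 0.00640 M⁻¹ s⁻¹)
    nucleophile + acid set free ⇌ protonated nucleophile, settled at all times (K = 390 M⁻¹)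
    acid set free + free base ⇌ salt of the base (K = 1.20 × 10⁵ M⁻¹, k = 0.0680 M⁻¹ s⁻¹)
    nucleophile ⇌ dormant form (K = 1.40, k = 1.60 × 10⁻⁴ s⁻¹)
    2 free base → self-condensation product (k = 5.60 × 10⁻⁴ M⁻¹ s⁻¹)
    acid set free → by-product carried off (k = 2.20 × 10⁻⁴ s⁻¹)

The asked flask, at ratio 1.10, keeps 0.22% of its electrophile at 2.5 d. A neighbouring flask keeps the birch recipe but is charged with 0.049 M of protonated nucleophile. Its ratio is 0.662, which lies below one, so the same reckoning stops it at that fraction of its electrophile. At 2.5 d the neighbouring flask shows 66.2% reacted, its target holds 66.2%, and 34% of its charged electrophile is still there, unbound.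

All runs are simulated with made-up constants, and the scatter is random.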